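**Retrosynthetic overview**
1. The target is epigallocatechin 3-O-gallate-(4β→8)-epigallocatechin. The last C–C bond made is C4–C8′, by Friedel–Crafts arylation of a C4 methyl ether of the upper unit with penta-O-benzylepigallocatechin (chiral pool; all lower-unit rings bought), followed by one hydrogenolysis.
2. Ring C of the upper unit (O1, C2, C3, C4, C4a, C8a) is cut at C4–C3 and O1–C2: a hetero-Diels–Alder reaction of an o-quinone methide with a (Z)-2-arylethenyl gallate. Three components (salicylaldehyde, HC(OMe)3, enol ester) give ring C, C2, C3, the gallate ester and the C4 leaving group in one operation.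
3. Enabling feature: O1–C8a=C4a–C4 is a latent o-quinone methide of phloroglucinol ring A. Phenolic O1 is ortho to benzylic C4, and C4, as the diaryl-methine carbon of the interflavan bond, sits at aldehyde oxidation level. The cis C2-aryl/C3-O-galloyl pair is a Z enol ester.
4. Precursor shaping: bromine at C6 and C8 of ring A blocks Friedel–Crafts self-condensation, makes the o-quinone methide more electrophilic, and leaves in the final hydrogenolysis. The Z enol ester comes from alkyne plus acid.
5. Ring order: rings A, B, the galloyl ring and the three rings of the lower unit arrive intact. Ring C of the upper unit is the only ring built and the last ring closed.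

Key step: step 5

Assumption: the sense of asymmetric induction in step 5 cannot be assigned beforehand; the enantiomer of the acid used is the one leading to the (2R,3R) series.

**Route**

Step 1
Reactants: 1 3,5-bis(benzyloxy)phenol
Product: 2 4,6-bis(benzyloxy)-2-hydroxybenzaldehyde
Conditions: MgCl2, Et3N, (CH2O)n, MeCN, reflux
Reagents that add atoms: paraformaldehyde (formaldehyde) C=O
Why: Magnesium-mediated ortho-formylation (Casnati–Skattebøl reaction): the magnesium phenoxide delivers formaldehyde only ortho to the hydroxyl group and a second formaldehyde oxidizes the benzylic alkoxide, so the aldehyde should enter between OH and OBn; no stereocenter is formed.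

Step 2
Reactants: 2 4,6-bis(benzyloxy)-2-hydroxybenzaldehyde
Product: 3 4,6-bis(benzyloxy)-3,5-dibromo-2-hydroxybenzaldehyde
Conditions: NBS (2.1 equiv), CH2Cl2, 0 °C → rt
Reagents that add atoms: N-bromosuccinimide O=C1CCC(=O)N1Br
Why: Electrophilic aromatic bromination: the two free ring positions are each ortho/para to three oxygen substituents and should be brominated by NBS while the unactivated phenyl rings of the benzyl ethers stay untouched; no stereocenter is formed.

Step 3
Reactants: 4 3,4,5-tris(benzyloxy)benzaldehyde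
Product: 5 1,2,3-tris(benzyloxy)-5-ethynylbenzene
Conditions: dimethyl (1-diazo-2-oxopropyl)phosphonate, K2CO3, MeOH/THF, rt
Reagents that add atoms: dimethyl (1-diazo-2-oxopropyl)phosphonate CC(=O)C(=[N+]=[N-])P(=O)(OC)OC
Why: Seyferth–Gilbert homologation in the Ohira–Bestmann variant should convert the non-enolizable aryl aldehyde into the terminal alkyne under mild base; no stereocenter is formed.

Step 4
Reactants: 5 1,2,3-tris(benzyloxy)-5-ethynylbenzene; 6 3,4,5-tris(benzyloxy)benzoic acid
Product: 7 (Z)-2-[3,4,5-tris(benzyloxy)phenyl]ethenyl 3,4,5-tris(benzyloxy)benzoate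
Conditions: [RuCl2(p-cymene)]2 (2 mol%), P(4-ClC6H4)3 (6 mol%), DMAP (8 mol%), toluene, 60 °C
Reagents that add atoms: none
Why: Ruthenium-catalysed anti-Markovnikov hydro-oxycarbonylation of a terminal alkyne: the carboxylate attacks the metal-bound terminal carbon of a ruthenium vinylidene and net trans addition should give the Z enol ester, whose geometry later becomes the 2,3-cis relationship.

Step 5
Reactants: 3 4,6-bis(benzyloxy)-3,5-dibromo-2-hydroxybenzaldehyde; 7 (Z)-2-[3,4,5-tris(benzyloxy)phenyl]ethenyl 3,4,5-tris(benzyloxy)benzoate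
Product: 10 (2R,3R,4S)-5,7-bis(benzyloxy)-6,8-dibromo-4-methoxy-2-[3,4,5-tris(benzyloxy)phenyl]chroman-3-yl 3,4,5-tris(benzyloxy)benzoate, via acetal 8 (not isolated), via o-quinone methide 9 (not isolated)
Conditions: HC(OMe)3 (2 equiv), 3,3′-bis(2,4,6-triisopropylphenyl)-1,1′-binaphthyl-2,2′-diyl N-triflylphosphoramide (10 mol%, enantiomer selected for the (2R,3R) product), 5 Å MS, CH2Cl2, rt; then 7 (1.5 equiv), −30 → 0 °C
Reagents that add atoms: trimethyl orthoformate COC(OC)OC
Why: Proposed new method: the acid turns 3 and the orthoformate into acetal 8, which loses methanol to the o-quinone methide 9 (O1=C8a–C4a=C4–OMe, reacting as its O-protonated oxocarbenium ion paired with the chiral phosphoramide anion), and this heterodiene adds the Z enol ester 7 in an inverse-electron-demand hetero-Diels–Alder reaction, the acyloxy carbon (C3) bonding to C4 and O1 to the benzylic carbon (C2). The closest known reactions are the acid-promoted three-component chroman synthesis from salicylaldehydes, trimethyl orthoformate and alkenes, and the chiral N-triflylphosphoramide-catalysed [4+2] cycloaddition of o-quinone methides with styrenes; new is a 2-acyloxystyrene as the 2π partner. Ring C is closed by an intermolecular [4+2] cycloaddition that forms C4–C3 and O1–C2, concerted but asynchronous. C2 and C3 should be set cis by suprafacial addition to the Z double bond and in the (2R,3R) sense by the chiral counter-anion held at O1–H beside the forming O1–C2 bond, while C4 (OMe) is expected to settle 3,4-trans by acid-mediated ionization and re-addition anti to the gallate and is erased in step 7 in any case. The step needs regioselectivity (cationic character at aryl-bearing C2, not at the acyloxy carbon), which the electron-rich tris(benzyloxy)phenyl group and the ester-delocalized, poorly donating acyloxy oxygen should secure, and chemoselectivity over Friedel–Crafts self-condensation, which the bromine atoms at both free positions of ring A secure while also raising the electrophilicity of 9.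

Step 6
Reactants: 11 (−)-epigallocatechin
Product: 12 5,7,3′,4′,5′-penta-O-benzyl-(−)-epigallocatechin
Conditions: BnBr (5.5 equiv), K2CO3, DMF, −10 °C → rt, argon
Reagents that add atoms: benzyl bromide BrCc1ccccc1
Why: Williamson ether synthesis: the five phenols should be alkylated under carbonate conditions that leave the secondary C3 alcohol free, and the two chiral-pool stereocenters are not touched (low temperature and exclusion of air limit C2 epimerization and oxidation of the pyrogallol ring).

Step 7
Reactants: 10 (2R,3R,4S)-5,7-bis(benzyloxy)-6,8-dibromo-4-methoxy-2-[3,4,5-tris(benzyloxy)phenyl]chroman-3-yl 3,4,5-tris(benzyloxy)benzoate; 12 5,7,3′,4′,5′-penta-O-benzyl-(−)-epigallocatechin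
Product: 13 5,7,3′,4′,5′-penta-O-benzyl-6,8-dibromo-3-O-[3,4,5-tris(benzyloxy)benzoyl]epigallocatechin-(4β→8)-5,7,3′,4′,5′-penta-O-benzylepigallocatechin
Conditions: 12 (3 equiv, excess recovered), TMSOTf (0.2 equiv), CH2Cl2, −78 → −40 °C; then Et3N
Reagents that add atoms: none
Why: Lewis-acid-mediated Friedel–Crafts arylation at C4 of a 4-alkoxyflavan (the standard interflavan coupling): TMSOTf ionizes the C4 methyl ether to the ring-A-stabilized benzylic cation, the cis C3 gallate shields its own face (dioxolenium participation) so that C8 of 12, the most nucleophilic carbon of its phloroglucinol ring, should attack anti and set C4 as 3,4-trans (4β→8), while the bromines prevent self-condensation of the electrophile.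

Step 8
Reactants: 13 5,7,3′,4′,5′-penta-O-benzyl-6,8-dibromo-3-O-[3,4,5-tris(benzyloxy)benzoyl]epigallocatechin-(4β→8)-5,7,3′,4′,5′-penta-O-benzylepigallocatechin
Product: 14 (−)-epigallocatechin 3-O-gallate-(4β→8)-(−)-epigallocatechin
Conditions: H2 (1 atm), Pd(OH)2/C, Et3N (2.2 equiv), THF/MeOH/H2O, rt
Reagents that add atoms: none
Why: Heterogeneous hydrogenolysis over Pd(OH)2/C should cleave the thirteen benzyl ethers and, with Et3N as HBr scavenger, the two aryl C–Br bonds, while the gallate ester, the interflavan bond and all five stereocenters are inert to these conditions.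

**Compound list**
1 | 3,5-bis(benzyloxy)phenol | Oc1cc(OCc2ccccc2)cc(OCc2ccccc2)c1 | starting material
2 | 4,6-bis(benzyloxy)-2-hydroxybenzaldehyde | O=Cc1c(O)cc(OCc2ccccc2)cc1OCc1ccccc1 | intermediate
3 | 4,6-bis(benzyloxy)-3,5-dibromo-2-hydroxybenzaldehyde | O=Cc1c(O)c(Br)c(OCc2ccccc2)c(Br)c1OCc1ccccc1 | intermediate
4 | 3,4,5-tris(benzyloxy)benzaldehyde | O=Cc1cc(OCc2ccccc2)c(OCc2ccccc2)c(OCc2ccccc2)c1 | starting material
5 | 1,2,3-tris(benzyloxy)-5-ethynylbenzene | C#Cc1cc(OCc2ccccc2)c(OCc2ccccc2)c(OCc2ccccc2)c1 | intermediate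
6 | 3,4,5-tris(benzyloxy)benzoic acid | OC(=O)c1cc(OCc2ccccc2)c(OCc2ccccc2)c(OCc2ccccc2)c1 | starting material
7 | (Z)-2-[3,4,5-tris(benzyloxy)phenyl]ethenyl 3,4,5-tris(benzyloxy)benzoate | O=C(O/C=C\c1cc(OCc2ccccc2)c(OCc2ccccc2)c(OCc2ccccc2)c1)c1cc(OCc2ccccc2)c(OCc2ccccc2)c(OCc2ccccc2)c1 | intermediate
8 | 3,5-bis(benzyloxy)-2,4-dibromo-6-(dimethoxymethyl)phenol (acetal, formed in the flask in step 5) | COC(OC)c1c(O)c(Br)c(OCc2ccccc2)c(Br)c1OCc1ccccc1 | intermediate
9 | (6E)-3,5-bis(benzyloxy)-2,4-dibromo-6-(methoxymethylidene)cyclohexa-2,4-dien-1-one (o-quinone methide, formed in the flask in step 5) | CO/C=C1/C(=O)C(Br)=C(OCc2ccccc2)C(Br)=C1OCc1ccccc1 | intermediate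
10 | (2R,3R,4S)-5,7-bis(benzyloxy)-6,8-dibromo-4-methoxy-2-[3,4,5-tris(benzyloxy)phenyl]chroman-3-yl 3,4,5-tris(benzyloxy)benzoate | O=C(O[C@@H]1[C@@H](OC)c2c(OCc3ccccc3)c(Br)c(OCc3ccccc3)c(Br)c2O[C@@H]1c1cc(OCc2ccccc2)c(OCc2ccccc2)c(OCc2ccccc2)c1)c1cc(OCc2ccccc2)c(OCc2ccccc2)c(OCc2ccccc2)c1 | intermediate
11 | (−)-epigallocatechin, (2R,3R) | Oc1cc(O)c2c(c1)O[C@H](c1cc(O)c(O)c(O)c1)[C@H](O)C2 | starting material
12 | 5,7,3′,4′,5′-penta-O-benzyl-(−)-epigallocatechin, (2R,3R)-5,7-bis(benzyloxy)-2-[3,4,5-tris(benzyloxy)phenyl]chroman-3-ol | c1ccccc1COc1cc(OCc2ccccc2)c2c(c1)O[C@H](c1cc(OCc3ccccc3)c(OCc3ccccc3)c(OCc3ccccc3)c1)[C@H](O)C2 | intermediate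
13 | 5,7,3′,4′,5′-penta-O-benzyl-6,8-dibromo-3-O-[3,4,5-tris(benzyloxy)benzoyl]epigallocatechin-(4β→8)-5,7,3′,4′,5′-penta-O-benzylepigallocatechin | O=C(O[C@@H]1[C@@H](c2c(OCc3ccccc3)cc(OCc3ccccc3)c3c2O[C@H](c2cc(OCc4ccccc4)c(OCc4ccccc4)c(OCc4ccccc4)c2)[C@H](O)C3)c2c(OCc3ccccc3)c(Br)c(OCc3ccccc3)c(Br)c2O[C@@H]1c1cc(OCc2ccccc2)c(OCc2ccccc2)c(OCc2ccccc2)c1)c1cc(OCc2ccccc2)c(OCc2ccccc2)c(OCc2ccccc2)c1 | intermediate
14 | (−)-epigallocatechin 3-O-gallate-(4β→8)-(−)-epigallocatechin | O=C(O[C@@H]1[C@@H](c2c(O)cc(O)c3c2O[C@H](c2cc(O)c(O)c(O)c2)[C@H](O)C3)c2c(O)cc(O)cc2O[C@@H]1c1cc(O)c(O)c(O)c1)c1cc(O)c(O)c(O)c1 | target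

**Step count and risks**

Total step count: 8. Longest linear sequence: 5 steps (steps 1, 2, 5, 7, 8 from compound 1, or steps 3, 4, 5, 7, 8 from compound 4).

Steps most likely to fail:

Step 5 (Proposed new method). The cycloaddition may take the opposite regiochemical course, with O1 bonding to the acyloxy carbon. The Z enol ester may isomerize under the acid before it reacts, or the ring may close stepwise with loss of the cis relationship. The chiral anion may also discriminate the two alkene faces poorly. The fallback uses known chemistry, sets out from compounds 12 and 6 and comes back to the route at the target 14. Benzylic oxidation of 12 with DDQ in CH2Cl2/MeOH should give 4β-methoxy-5,7,3′,4′,5′-penta-O-benzylepigallocatechin F1, methanol adding anti to the C3 hydroxyl. Steglich esterification of F1 with acid 6 (DCC, DMAP, CH2Cl2) should give 4β-methoxy-5,7,3′,4′,5′-penta-O-benzyl-3-O-[3,4,5-tris(benzyloxy)benzoyl]epigallocatechin F2, the bromine-free analogue of 10. TMSOTf-mediated coupling of F2 with 12 as in step 7 should give 5,7,3′,4′,5′-penta-O-benzyl-3-O-[3,4,5-tris(benzyloxy)benzoyl]epigallocatechin-(4β→8)-5,7,3′,4′,5′-penta-O-benzylepigallocatechin F3. Hydrogenolysis of F3 over Pd(OH)2/C then gives 14.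

Step 7. Ionization of the hindered, bromine-deactivated C4 methyl ether may be slow, so that acid-mediated decomposition of the partners or attack through C6 of the nucleophile competes. The fallback sets out from compound 10 and comes back at compound 13, and replaces oxophilic by thiophilic activation. Thiolysis of 10 with benzyl mercaptan and BF3·OEt2 in CH2Cl2 (a small, strong nucleophile in excess, added anti to the gallate) should give (2R,3S,4S)-4-(benzylsulfanyl)-5,7-bis(benzyloxy)-6,8-dibromo-2-[3,4,5-tris(benzyloxy)phenyl]chroman-3-yl 3,4,5-tris(benzyloxy)benzoate F4. Irreversible activation of F4 with AgBF4 in THF at 0 °C in the presence of 12 should then form the 4β→8 bond of 13.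

Step 4. The catalyst may give Markovnikov addition, or the Z enol ester may be eroded to the E isomer, which would end as the 2,3-trans series after step 5. The fallback sets out from compound 5 and comes back at compound 7, and fixes the geometry at boron before the C–O bond is made. Rhodium-catalysed trans-hydroboration of 5 ([Rh(cod)Cl]2, P(i-Pr)3, Et3N, catecholborane, then aqueous hydrolysis) should give (Z)-2-[3,4,5-tris(benzyloxy)phenyl]ethenylboronic acid F5. Chan–Lam coupling of F5 with acid 6 (Cu(OAc)2, Et3N, 4 Å MS, air, CH2Cl2) should give 7 with retention of the double-bond geometry.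

Further compounds
F1 | step 5 | 4β-methoxy-5,7,3′,4′,5′-penta-O-benzylepigallocatechin | O[C@@H]1[C@@H](OC)c2c(OCc3ccccc3)cc(OCc3ccccc3)cc2O[C@@H]1c1cc(OCc2ccccc2)c(OCc2ccccc2)c(OCc2ccccc2)c1
F2 | step 5 | 4β-methoxy-5,7,3′,4′,5′-penta-O-benzyl-3-O-[3,4,5-tris(benzyloxy)benzoyl]epigallocatechin | O=C(O[C@@H]1[C@@H](OC)c2c(OCc3ccccc3)cc(OCc3ccccc3)cc2O[C@@H]1c1cc(OCc2ccccc2)c(OCc2ccccc2)c(OCc2ccccc2)c1)c1cc(OCc2ccccc2)c(OCc2ccccc2)c(OCc2ccccc2)c1
F3 | step 5 | 5,7,3′,4′,5′-penta-O-benzyl-3-O-[3,4,5-tris(benzyloxy)benzoyl]epigallocatechin-(4β→8)-5,7,3′,4′,5′-penta-O-benzylepigallocatechin | O=C(O[C@@H]1[C@@H](c2c(OCc3ccccc3)cc(OCc3ccccc3)c3c2O[C@H](c2cc(OCc4ccccc4)c(OCc4ccccc4)c(OCc4ccccc4)c2)[C@H](O)C3)c2c(OCc3ccccc3)cc(OCc3ccccc3)cc2O[C@@H]1c1cc(OCc2ccccc2)c(OCc2ccccc2)c(OCc2ccccc2)c1)c1cc(OCc2ccccc2)c(OCc2ccccc2)c(OCc2ccccc2)c1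
F4 | step 7 | (2R,3S,4S)-4-(benzylsulfanyl)-5,7-bis(benzyloxy)-6,8-dibromo-2-[3,4,5-tris(benzyloxy)phenyl]chroman-3-yl 3,4,5-tris(benzyloxy)benzoate | O=C(O[C@@H]1[C@@H](SCc2ccccc2)c2c(OCc3ccccc3)c(Br)c(OCc3ccccc3)c(Br)c2O[C@@H]1c1cc(OCc2ccccc2)c(OCc2ccccc2)c(OCc2ccccc2)c1)c1cc(OCc2ccccc2)c(OCc2ccccc2)c(OCc2ccccc2)c1
F5 | step 4 | (Z)-2-[3,4,5-tris(benzyloxy)phenyl]ethenylboronic acid | OB(O)/C=C\c1cc(OCc2ccccc2)c(OCc2ccccc2)c(OCc2ccccc2)c1
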